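Hardest feature: ring A is fully substituted. C5, C6, C7 and C8 all carry oxygen and only O6 is methylated, a pattern that no benzenoid building block offers.
Enabling feature: C5(OH)–C6(OMe)–C7(OH)–C8(OH) is a chain of four oxygen-bearing carbons whose ends are para (a hydroquinone). This chain is the four carbons of squaric acid, and C4a=C8a is one C=C bond of a 4H-pyran-4-one.
Cuts: C8–C8a and C5–C4a (ring A falls into a mixed tert-butyl methyl squarate and a 3-aryl-5-iodo-4-pyranone), then C3–C1' (Suzuki), then C1'–B (C–H borylation).
Forward: ring C is bought as 4H-pyran-4-one and ring B is coupled to it. C5–C4a is made by Grignard addition, and ring A arises last by 4π opening and 6π closure of the cyclobutenone.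
O6 and O7 are told apart before ring A exists (OMe against OtBu on the squarate), and one acid step at the end frees O7 and O3'.
Stereochemistry: the target has none, and the two transient sp3 centres on the way are racemic and are erased.
Key step: step 7

Assumption: the target SMILES holds no stereocentre and no configured double bond, so the request for a single enantiomer places no demand on the route.

Step 1
Reactants: 1 2,3-dimethoxyphenol
Product: 2 1,2-dimethoxy-3-(methoxymethoxy)benzene
Conditions: NaH, MOMCl, DMF, 0 °C → rt
Reagents that add atoms: chloromethyl methyl ether (MOMCl), COCCl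
Why: Williamson-type O-alkylation of the sodium phenoxide gives an acetal ether that withstands base, palladium, magnesium reagents and heat and is removed by acid in the last step.

Step 2
Reactants: 2 1,2-dimethoxy-3-(methoxymethoxy)benzene
Product: 3 2-[3,4-dimethoxy-5-(methoxymethoxy)phenyl]-4,4,5,5-tetramethyl-1,3,2-dioxaborolane
Conditions: [Ir(OMe)(cod)]2 (cat.), dtbpy (cat.), B2pin2 (1 equiv), THF, 80 °C
Reagents that add atoms: bis(pinacolato)diboron, CC1(C)OB(OC1(C)C)B2OC(C)(C)C(C)(C)O2
Why: Iridium-catalysed C–H borylation is governed by sterics, and in a 1,2,3-trisubstituted benzene only C5–H has no ortho neighbour, which puts boron on the future C1'.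

Step 3
Reactants: 4 4H-pyran-4-one
Product: 5 3,5-diiodo-4H-pyran-4-one
Conditions: I2, PhI(OCOCF3)2, pyridine, CH2Cl2, rt, dark
Reagents that add atoms: iodine, II
Why: Electrophilic α-iodination of a β-oxygenated enone with trifluoroacetyl hypoiodite made in situ strikes C3 and C5, the nucleophilic enol-ether β-carbons, and is done before the electron-rich ring B is present so that nothing competes.

Step 4
Reactants: 3 2-[3,4-dimethoxy-5-(methoxymethoxy)phenyl]-4,4,5,5-tetramethyl-1,3,2-dioxaborolane; 5 3,5-diiodo-4H-pyran-4-one (2 equiv)
Product: 6 3-[3,4-dimethoxy-5-(methoxymethoxy)phenyl]-5-iodo-4H-pyran-4-one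
Conditions: Pd(dppf)Cl2 (cat.), K2CO3, 1,4-dioxane/H2O, 45 °C
Reagents that add atoms: none
Why: Suzuki–Miyaura coupling of the kind used on 3-iodochromones makes C3–C1', and because the two C–I bonds are equivalent, single coupling is enforced by an excess of 5, which is recovered.

Step 5
Reactants: 7 dimethyl squarate (3,4-dimethoxycyclobut-3-ene-1,2-dione)
Product: 8 3-tert-butoxy-4-methoxycyclobut-3-ene-1,2-dione
Conditions: KOtBu (1.0 equiv, slow addition), THF, −78 → −30 °C; then 1 M HCl (1.0 equiv), 0 °C
Reagents that add atoms: potassium tert-butoxide, CC(C)(C)[O-].[K+]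
Why: Addition–elimination at a ring carbon (transesterification of a vinylogous ester) should stop after one exchange, because the tetrahedral intermediate expels the better leaving group methoxide and the first tert-butoxy group hinders a second attack.

Step 6
Reactants: 6 3-[3,4-dimethoxy-5-(methoxymethoxy)phenyl]-5-iodo-4H-pyran-4-one; 8 3-tert-butoxy-4-methoxycyclobut-3-ene-1,2-dione
Product: 10 (±)-2-tert-butoxy-4-{5-[3,4-dimethoxy-5-(methoxymethoxy)phenyl]-4-oxo-4H-pyran-3-yl}-4-hydroxy-3-methoxycyclobut-2-en-1-one, via pyranonylmagnesium chloride 9 (not isolated)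
Conditions: iPrMgCl·LiCl, THF, −40 °C; then 8, −40 → −20 °C; sat. aq NH4Cl
Reagents that add atoms: none
Why: Iodine–magnesium exchange on an α-iodo-β-oxygenated enone followed by 1,2-addition of the alkenylmagnesium to a squarate ester (the standard entry to 4-hydroxycyclobutenones) makes C5–C4a, the tert-butoxy group shields the carbonyl group beside it so that attack should fall on the carbonyl carbon next to C–OMe, and the carbinol centre is formed racemic without consequence because step 7 erases it.

Step 7
Reactants: 10 (±)-2-tert-butoxy-4-{5-[3,4-dimethoxy-5-(methoxymethoxy)phenyl]-4-oxo-4H-pyran-3-yl}-4-hydroxy-3-methoxycyclobut-2-en-1-one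
Product: 13 7-tert-butoxy-3-[3,4-dimethoxy-5-(methoxymethoxy)phenyl]-5,8-dihydroxy-6-methoxy-4H-chromen-4-one, via dienylketene 11 (not isolated), via cyclohexadienone 12 (not isolated)
Conditions: degassed toluene (0.02 M), Ar, 110 °C
Reagents that add atoms: none
Why: This is a Moore rearrangement (thermal ring expansion of a 4-alkenyl- or 4-heteroaryl-4-hydroxycyclobutenone): conrotatory 4π opening of the C1–C4 bond of 10 gives dienylketene 11, a 6π electrocyclisation joins the ketene carbon (future C8) to the pyranone CH next to the ring oxygen (future C8a), and enolisation of cyclohexadienone 12 gives the aromatic hydroquinone. The only ring closed is ring A, by a six-membered all-carbon 6π electrocyclic closure that forms C8–C8a, C5–C4a being in place since step 6. The torquoselectivity needed is outward rotation of the hydroxyl group, the normal preference of a donor at C4 of a cyclobutenone, which turns the pyranonyl group inward towards the ketene. Site selectivity is fixed by the substrate, because the other neighbour of C4a is the C4 carbonyl carbon, so that C8a is the only atom on which a six-membered carbocycle can close. The order C5–OH, C6–OMe, C7–OtBu, C8–OH is copied from the order C4, C3, C2, C1 of the cyclobutenone, so all four oxygens arrive differentiated in one operation. No stereocentre is set, since the carbinol centre of 10 and the C8a centre of 12 both become sp2.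

Step 8
Reactants: 13 7-tert-butoxy-3-[3,4-dimethoxy-5-(methoxymethoxy)phenyl]-5,8-dihydroxy-6-methoxy-4H-chromen-4-one
Product: 14 5,7,8-trihydroxy-3-(3-hydroxy-4,5-dimethoxyphenyl)-6-methoxy-4H-chromen-4-one (target)
Conditions: TFA/CH2Cl2/H2O (10:10:1), Ar, 0 °C → rt
Reagents that add atoms: none
Why: Acidolysis removes the aryl tert-butyl ether as isobutene (E1) and hydrolyses the MOM acetal while the three methyl ethers stay, and the cold, air-free medium should prevent both oxidation of the 5,7,8-trihydroxy ring and acid-induced opening and reclosure of ring C.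

Compound list
1 | 2,3-dimethoxyphenol | COc1cccc(O)c1OC | starting material
2 | 1,2-dimethoxy-3-(methoxymethoxy)benzene | COCOc1cccc(OC)c1OC | intermediate
3 | 2-[3,4-dimethoxy-5-(methoxymethoxy)phenyl]-4,4,5,5-tetramethyl-1,3,2-dioxaborolane | COCOc1cc(B2OC(C)(C)C(C)(C)O2)cc(OC)c1OC | intermediate
4 | 4H-pyran-4-one | O=c1ccocc1 | starting material
5 | 3,5-diiodo-4H-pyran-4-one | O=c1c(I)cocc1I | intermediate
6 | 3-[3,4-dimethoxy-5-(methoxymethoxy)phenyl]-5-iodo-4H-pyran-4-one | COCOc1cc(-c2cocc(I)c2=O)cc(OC)c1OC | intermediate
7 | dimethyl squarate (3,4-dimethoxycyclobut-3-ene-1,2-dione) | COC1=C(OC)C(=O)C1=O | starting material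
8 | 3-tert-butoxy-4-methoxycyclobut-3-ene-1,2-dione | COC1=C(OC(C)(C)C)C(=O)C1=O | intermediate
9 | {5-[3,4-dimethoxy-5-(methoxymethoxy)phenyl]-4-oxo-4H-pyran-3-yl}magnesium chloride | COCOc1cc(-c2cocc([Mg]Cl)c2=O)cc(OC)c1OC | intermediate
10 | (±)-2-tert-butoxy-4-{5-[3,4-dimethoxy-5-(methoxymethoxy)phenyl]-4-oxo-4H-pyran-3-yl}-4-hydroxy-3-methoxycyclobut-2-en-1-one (racemic) | COCOc1cc(-c2cocc(C3(O)C(OC)=C(OC(C)(C)C)C3=O)c2=O)cc(OC)c1OC | intermediate
11 | (Z)-2-tert-butoxy-4-hydroxy-3-methoxy-4-(5-aryl-4-oxo-4H-pyran-3-yl)buta-1,3-dien-1-one, pyranonyl cis to the ketene arm | COCOc1cc(-c2cocc(/C(O)=C(OC)\C(OC(C)(C)C)=C=O)c2=O)cc(OC)c1OC | intermediate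
12 | (±)-7-tert-butoxy-3-[3,4-dimethoxy-5-(methoxymethoxy)phenyl]-5-hydroxy-6-methoxy-8aH-chromene-4,8-dione (racemic) | COCOc1cc(C2=COC3C(=O)C(OC(C)(C)C)=C(OC)C(O)=C3C2=O)cc(OC)c1OC | intermediate
13 | 7-tert-butoxy-3-[3,4-dimethoxy-5-(methoxymethoxy)phenyl]-5,8-dihydroxy-6-methoxy-4H-chromen-4-one | COCOc1cc(-c2coc3c(O)c(OC(C)(C)C)c(OC)c(O)c3c2=O)cc(OC)c1OC | intermediate
14 | 5,7,8-trihydroxy-3-(3-hydroxy-4,5-dimethoxyphenyl)-6-methoxy-4H-chromen-4-one (5,7,8,3'-tetrahydroxy-6,4',5'-trimethoxyisoflavone, achiral) | COc1cc(-c2coc3c(O)c(O)c(OC)c(O)c3c2=O)cc(O)c1OC | target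

Total step count: 8
Longest linear sequence: 6 (steps 1, 2, 4, 6, 7, 8)

Steps most likely to fail

**Step 6.** The danger is poor site selectivity between the two carbonyl groups of 8, which would place OMe and OtBu the wrong way round on ring A.
- The fallback takes the choice away from the addition. It sets out from 9, which is added to the symmetrical di-tert-butyl squarate F1 (bought, or made from disilver squarate and tert-butyl chloride). Both carbonyl groups of this ester are the same, and the addition gives the 2,3-di-tert-butoxy-4-hydroxycyclobutenone F2.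
- In F2 only the tert-butoxy group next to the carbinol carbon is a vinylogous tert-butyl ester. A short exposure to TFA in CH2Cl2 at 0 °C should remove it alone and give the 2-tert-butoxy-3,4-dihydroxycyclobutenone (vinylogous acid) F3.
- In F3 the two oxygen-bearing carbons that flank the carbinol carbon are interchanged by tautomerism. O-methylation with TMSCHN2 at either oxygen therefore gives one and the same constitution, and the route is rejoined at 10.

**Step 7.** The danger is slow closure of the ketene onto the electron-poor C8a=C4a bond. Forcing temperatures would then be needed, and return to the cyclobutenone, capture of the ketene by its own hydroxyl group and thermal loss of the MOM ether beside an acidic hydroquinone could take over.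
- The fallback builds ring A before ring B is attached. It sets out from 5. One equivalent of iPrMgCl·LiCl should exchange only one iodine, because the (5-iodo-4-oxo-4H-pyran-3-yl)magnesium chloride F4 is deactivated towards a second exchange.
- Addition to 8 gives 2-tert-butoxy-4-hydroxy-4-(5-iodo-4-oxo-4H-pyran-3-yl)-3-methoxycyclobut-2-en-1-one F5. This small substrate has no MOM group and can be heated hard for a short time in a flow coil.
- The ring expansion gives 7-tert-butoxy-5,8-dihydroxy-3-iodo-6-methoxy-4H-chromen-4-one F6. A degassed Suzuki–Miyaura coupling of F6 with 3 rejoins the route at 13. This order also replaces the excess-controlled coupling of step 4 by a self-limiting exchange.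

**Step 5.** The danger is attack of the hindered alkoxide on the methyl carbon instead of the ring carbon (dealkylation to the squarate monoanion), or a second exchange.
- The fallback changes from addition–elimination to an SN1-type O-alkylation. It sets out from 7, which is half-saponified with one equivalent of NaOH. The anion formed resists further attack, and acidification gives 3-hydroxy-4-methoxycyclobut-3-ene-1,2-dione (monomethyl squarate) F7.
- This strong acid is treated with tert-butyl 2,2,2-trichloroacetimidate in CH2Cl2/cyclohexane. Capture of the tert-butyl cation by either oxygen of the delocalised anion gives the same 1,2-diester, and the route is rejoined at 8.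

Further compounds
F1 | step 6 | di-tert-butyl squarate (3,4-di-tert-butoxycyclobut-3-ene-1,2-dione) | CC(C)(C)OC1=C(OC(C)(C)C)C(=O)C1=O
F2 | step 6 | (±)-2,3-di-tert-butoxy-4-{5-[3,4-dimethoxy-5-(methoxymethoxy)phenyl]-4-oxo-4H-pyran-3-yl}-4-hydroxycyclobut-2-en-1-one | COCOc1cc(-c2cocc(C3(O)C(OC(C)(C)C)=C(OC(C)(C)C)C3=O)c2=O)cc(OC)c1OC
F3 | step 6 | (±)-2-tert-butoxy-4-{5-[3,4-dimethoxy-5-(methoxymethoxy)phenyl]-4-oxo-4H-pyran-3-yl}-3,4-dihydroxycyclobut-2-en-1-one | COCOc1cc(-c2cocc(C3(O)C(O)=C(OC(C)(C)C)C3=O)c2=O)cc(OC)c1OC
F4 | step 7 | (5-iodo-4-oxo-4H-pyran-3-yl)magnesium chloride | O=c1c(I)cocc1[Mg]Cl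
F5 | step 7 | (±)-2-tert-butoxy-4-hydroxy-4-(5-iodo-4-oxo-4H-pyran-3-yl)-3-methoxycyclobut-2-en-1-one | COC1=C(OC(C)(C)C)C(=O)C1(O)c1cocc(I)c1=O
F6 | step 7 | 7-tert-butoxy-5,8-dihydroxy-3-iodo-6-methoxy-4H-chromen-4-one | COc1c(O)c2c(=O)c(I)coc2c(O)c1OC(C)(C)C
F7 | step 5 | 3-hydroxy-4-methoxycyclobut-3-ene-1,2-dione (monomethyl squarate) | COC1=C(O)C(=O)C1=O
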